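**Assumption:** the SMILES is taken literally, i.e. (3S,6R,7R,8S,9R), 1(10)Z,4Z, a cis-fused 6,12-lactone (H-6 and H-7 on the same face) and a (2R,3R)-epoxyangelate; germacrane numbering (C1–C15) is used for positions; in step 13 the ligand antipode that delivers the 3S carbinol is the one used.

**Retrosynthetic overview**
1. The last step closes both rings in one flask: indium-mediated intramolecular allylation of an open-chain enal/allyl bromide forms C6–C7 (the bond nature makes when the farnesyl chain closes to the germacrane ring), then O6–C12 lactonisation; the C8 centre alone sets C6 and C7.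
2. The seco-chain comes from an α-acyloxy aldehyde by Morita–Baylis–Hillman homologation with methyl acrylate (C11–C13); the C3 acetate and C8 epoxyangelate are already in place.
3. C3–C4: asymmetric CrCl2/NiCl2 coupling with a (Z)-vinyl iodide made from but-2-yn-1-ol; C1=C10: Z-selective Wittig reaction of an α-silyloxy methyl ketone.
4. C8/C9 anti-diol: L-proline aldol of hydroxyacetone with dimethoxyacetaldehyde; side-chain acid: Sharpless epoxidation of angelyl alcohol.
5. Ring order: oxirane of the ester (step 2), then the ten-membered carbocycle and the γ-lactone together (step 18).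

**Route**

Step 1
Reactants: 1 angelic acid [(Z)-2-methylbut-2-enoic acid]
Product: 2 (Z)-2-methylbut-2-en-1-ol
Conditions: LiAlH4, Et2O, 0 °C
Reagents that add atoms: none
Why: Hydride reduction of the carboxylic acid to the allylic alcohol leaves the Z-trisubstituted alkene untouched and creates no stereocentre.

Step 2
Reactants: 2 (Z)-2-methylbut-2-en-1-ol
Product: 3 [(2S,3R)-2,3-dimethyloxiran-2-yl]methanol
Conditions: Ti(OiPr)4 (cat.), L-(+)-diethyl tartrate, t-BuOOH, 4 Å MS, CH2Cl2, −20 °C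
Reagents that add atoms: tert-butyl hydroperoxide, CC(C)(C)OO
Why: Sharpless asymmetric epoxidation; the L-(+)-tartrate/titanium catalyst selects the alkene face that gives the (2S,3R)-epoxy alcohol, and the Z-alkene fixes the cis relationship of CH2OH and the C3 methyl.

Step 3
Reactants: 3 [(2S,3R)-2,3-dimethyloxiran-2-yl]methanol
Product: 4 (2R,3R)-2,3-dimethyloxirane-2-carboxylic acid
Conditions: RuCl3 (cat.), NaIO4, EtOAc/MeCN/H2O, rt
Reagents that add atoms: water, O
Why: RuO4-catalysed oxidation of the primary alcohol to the acid does not touch the oxirane; C2 becomes R only through the change in CIP priority.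

Step 4
Reactants: 5 but-2-yn-1-ol
Product: 7 (Z)-3-iodobut-2-en-1-ol, via vinylalanate 6 (not isolated)
Conditions: NaAlH2(OCH2CH2OMe)2, THF, 0 °C; then I2, −78 °C
Reagents that add atoms: iodine, II; sodium bis(2-methoxyethoxy)aluminium dihydride, [Na+].[AlH2-](OCCOC)OCCOC (in 6 only)
Why: Hydroxyl-directed trans-hydroalumination places aluminium on C3 cis to CH2OH, and iodinolysis with retention gives the Z-vinyl iodide.

Step 5
Reactants: 7 (Z)-3-iodobut-2-en-1-ol
Product: 8 (Z)-3-iodobut-2-enal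
Conditions: MnO2, CH2Cl2, rt
Reagents that add atoms: none
Why: Allylic oxidation with MnO2 is neutral and keeps the Z geometry.

Step 6
Reactants: 8 (Z)-3-iodobut-2-enal
Product: 9 (Z)-3-iodo-1,1-dimethoxybut-2-ene
Conditions: HC(OMe)3, MeOH, pyridinium p-toluenesulfonate (cat.), rt
Reagents that add atoms: trimethyl orthoformate, COC(OC)OC
Why: Acid-catalysed acetalisation masks C6 as an acetal that survives the chromium coupling and is cleaved later together with the C7 acetal.

Step 7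
Reactants: 10 (3-hydroxypropyl)triphenylphosphonium bromide
Product: 11 triphenyl[3-(triethylsilyloxy)propyl]phosphonium bromide
Conditions: Et3SiCl, imidazole, CH2Cl2, rt
Reagents that add atoms: chlorotriethylsilane, CC[Si](Cl)(CC)CC
Why: O-Silylation gives a C1–C3 Wittig salt whose primary triethylsilyl ether can later be oxidised directly to the C3 aldehyde.

Step 8
Reactants: 12 hydroxyacetone; 13 2,2-dimethoxyacetaldehyde
Product: 14 (3S,4R)-3,4-dihydroxy-5,5-dimethoxypentan-2-one
Conditions: L-proline (30 mol%), DMSO, rt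
Reagents that add atoms: none
Why: Proline-catalysed direct aldol reaction; the hydroxylated E-enamine attacks the Re face of the non-enolisable aldehyde in a hydrogen-bonded chair transition state and gives the anti-diol that becomes C9 and C8.

Step 9
Reactants: 14 (3S,4R)-3,4-dihydroxy-5,5-dimethoxypentan-2-one
Product: 16 (3S,4R)-5,5-dimethoxy-3-(triethylsilyloxy)-4-(trimethylsilyloxy)pentan-2-one, via mono-TES ether 15 (not isolated)
Conditions: Et3SiCl (1.05 equiv), imidazole, CH2Cl2/DMF, −40 °C; then Me3SiCl, 0 °C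
Reagents that add atoms: chlorotriethylsilane, CC[Si](Cl)(CC)CC; chlorotrimethylsilane, C[Si](C)(C)Cl
Why: Regioselective silylation of the more acidic and less hindered α-keto hydroxyl (O9), by analogy with α-selective sulfonylation of 2,3-dihydroxy carbonyl compounds, followed by transient capping of the acetal-flanked O8 as a labile trimethylsilyl ether.

Step 10
Reactants: 16 (3S,4R)-5,5-dimethoxy-3-(triethylsilyloxy)-4-(trimethylsilyloxy)pentan-2-one; 11 triphenyl[3-(triethylsilyloxy)propyl]phosphonium bromide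
Product: 19 (2R,3R,4Z)-1,1-dimethoxy-4-methyl-3,7-bis(triethylsilyloxy)hept-4-en-2-ol, via ylide 17 (not isolated), via TMS ether 18 (not isolated)
Conditions: KN(SiMe3)2, THF, −78 °C; add 16, −78 to 0 °C; then citric acid, MeOH, 0 °C
Reagents that add atoms: none
Why: Wittig olefination of an α-silyloxy methyl ketone with a non-stabilised ylide is strongly Z-selective for the trisubstituted alkene (C2 cis to C9), and mild acid then removes only the trimethylsilyl group to free O8.

Step 11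
Reactants: 19 (2R,3R,4Z)-1,1-dimethoxy-4-methyl-3,7-bis(triethylsilyloxy)hept-4-en-2-ol; 4 (2R,3R)-2,3-dimethyloxirane-2-carboxylic acid
Product: 21 (2R,3R,4Z)-1,1-dimethoxy-4-methyl-3,7-bis(triethylsilyloxy)hept-4-en-2-yl (2R,3R)-2,3-dimethyloxirane-2-carboxylate, via mixed anhydride 20 (not isolated)
Conditions: 2,4,6-Cl3C6H2COCl, Et3N, THF, rt; then 19, DMAP, toluene, rt
Reagents that add atoms: 2,4,6-trichlorobenzoyl chloride, O=C(Cl)c1c(Cl)cc(Cl)cc1Cl (in 20 only)
Why: Yamaguchi esterification puts the final C8 ester on the only free hydroxyl without touching any stereocentre.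

Step 12
Reactants: 21 the epoxyangelate ester from step 11
Product: 23 (2R,3R,4Z)-1,1-dimethoxy-4-methyl-7-oxo-3-(triethylsilyloxy)hept-4-en-2-yl (2R,3R)-2,3-dimethyloxirane-2-carboxylate, via alkoxysulfonium salt 22 (not isolated)
Conditions: (COCl)2, DMSO, CH2Cl2, −78 to −40 °C; then Et3N, −78 °C
Reagents that add atoms: dimethyl sulfoxide, CS(C)=O (in 22 only)
Why: Swern oxidation converts a primary triethylsilyl ether directly into the aldehyde while the secondary allylic silyl ether, the acetal and the epoxy ester stay intact.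

Step 13
Reactants: 23 the C3 aldehyde from step 12; 9 (Z)-3-iodo-1,1-dimethoxybut-2-ene
Product: 24 (2R,3R,4Z,7S,8Z)-7-hydroxy-1,1,10,10-tetramethoxy-4,8-dimethyl-3-(triethylsilyloxy)deca-4,8-dien-2-yl (2R,3R)-2,3-dimethyloxirane-2-carboxylate
Conditions: CrCl2 (4 equiv), NiCl2 (2 mol%), N-[2-(4-isopropyl-4,5-dihydrooxazol-2-yl)-6-methylphenyl]methanesulfonamide, Et3N, THF/MeCN, rt
Reagents that add atoms: none
Why: Nozaki–Hiyama–Kishi coupling adds the alkenylchromium species to the aldehyde with retention of the Z geometry, and the chiral sulfonamide–chromium complex sets the C3 carbinol (S) by reagent control.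

Step 14
Reactants: 24 the C3 alcohol from step 13
Product: 25 (2R,3R,4Z,7S,8Z)-7-acetoxy-1,1,10,10-tetramethoxy-4,8-dimethyl-3-(triethylsilyloxy)deca-4,8-dien-2-yl (2R,3R)-2,3-dimethyloxirane-2-carboxylate
Conditions: Ac2O, pyridine, DMAP (cat.), CH2Cl2, 0 °C
Reagents that add atoms: acetic anhydride, CC(=O)OC(C)=O
Why: Acetylation of the only free hydroxyl installs the C3 acetate of the target.

Step 15
Reactants: 25 the bis-acetal acetate from step 14
Product: 27 (2R,3R,4Z,7S,8Z)-7-acetoxy-4,8-dimethyl-1,10-dioxo-3-(triethylsilyloxy)deca-4,8-dien-2-yl (2R,3R)-2,3-dimethyloxirane-2-carboxylate, via bis-collidinium salt 26 (not isolated)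
Conditions: Et3SiOTf, 2,4,6-collidine, CH2Cl2, 0 °C; then H2O, rt
Reagents that add atoms: water, O; 2,4,6-collidine, Cc1cc(C)nc(C)c1 (in 26 only); triethylsilyl trifluoromethanesulfonate, CC[Si](CC)(CC)OS(=O)(=O)C(F)(F)F (in 26 only)
Why: Silyl triflate/collidine acetal cleavage goes through pyridinium N,O-acetals that water hydrolyses under non-acidic conditions, with anchimeric help from the C8 acyloxy group at C7, so the silyl ether, the oxirane and the Z-enal survive.

Step 16
Reactants: 27 the dialdehyde from step 15; 28 methyl acrylate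
Product: 29 methyl (4S,5R,6Z,9S,10Z)-9-acetoxy-4-{[(2R,3R)-2,3-dimethyloxirane-2-carbonyl]oxy}-3-hydroxy-6,10-dimethyl-2-methylidene-12-oxo-5-(triethylsilyloxy)dodeca-6,10-dienoate (both C3 epimers)
Conditions: 1,4-diazabicyclo[2.2.2]octane (0.5 equiv), methyl acrylate (neat), rt
Reagents that add atoms: none
Why: Morita–Baylis–Hillman reaction occurs at the activated α-acyloxy aldehyde and not at the β,β-disubstituted enal; the new carbinol centre (C7) is a mixture that is erased in steps 17 and 18.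

Step 17
Reactants: 29 the Morita–Baylis–Hillman adduct from step 16
Product: 31 methyl (2Z,4S,5R,6Z,9S,10Z)-9-acetoxy-2-(bromomethyl)-4-{[(2R,3R)-2,3-dimethyloxirane-2-carbonyl]oxy}-6,10-dimethyl-12-oxo-5-(triethylsilyloxy)dodeca-2,6,10-trienoate, via mesylate 30 (not isolated)
Conditions: MsCl, Et3N, CH2Cl2, −20 °C; then LiBr, THF, 0 °C
Reagents that add atoms: lithium bromide, [Li+].[Br-]; methanesulfonyl chloride, CS(=O)(=O)Cl (in 30 only)
Why: Mesylation and SN2' displacement by bromide give the (Z)-2-(bromomethyl)enoate (C8 cis to CH2Br) from both C7 epimers.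

Step 18
Reactants: 31 the allyl bromide enal from step 17
Product: 34 (3S,6R,7R,8S,9R)-3-acetoxy-8-[(2R,3R)-2,3-epoxy-2-methylbutanoyloxy]-9-hydroxygermacra-1(10)Z,4Z,11(13)-trien-12,6-olide, via hydroxy ester 32 (not isolated), via TES lactone 33 (not isolated)
Conditions: In powder (3 equiv), THF/H2O 3:1, 1 mM (slow addition), rt; then 1 M HCl, rt
Reagents that add atoms: none
Why: Proposed new method: indium metal inserts into the allylic C–Br bond and the 2-(methoxycarbonyl)allylindium adds intramolecularly (SE2', six-membered chair transition state) to the C6 aldehyde to close the ten-membered ring at C6–C7; the Z-geometry puts C8 axial and the enal residue equatorial (6,7-syn, hence the cis-fused lactone), and allylic 1,3-strain keeps H-8 in the allyl plane so that the tether carbon C9 lies on the attacked face with the C8–O bond anti to the forming bond, which gives 7R and 6R from 8S; acid then lactonises O6 onto C12 and cleaves the silyl ether; the closest known reaction types are the intermolecular indium Barbier allylation of aldehydes with 2-(bromomethyl)alk-2-enoates to cis-α-methylene-γ-butyrolactones and the CrCl2-mediated allyl bromide–aldehyde macrocyclisation to ten-membered germacranolides.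

**Compound list**

1 | angelic acid, (Z)-2-methylbut-2-enoic acid | C/C=C(/C)C(=O)O | starting material
2 | (Z)-2-methylbut-2-en-1-ol | C/C=C(/C)CO | intermediate
3 | [(2S,3R)-2,3-dimethyloxiran-2-yl]methanol | OC[C@]1(C)O[C@@H]1C | intermediate
4 | (2R,3R)-2,3-dimethyloxirane-2-carboxylic acid (epoxyangelic acid) | OC(=O)[C@]1(C)O[C@@H]1C | intermediate
5 | but-2-yn-1-ol | CC#CCO | starting material
6 | sodium cyclic (Z)-vinylalanate (2,5-dihydro-1,2-oxaluminole ate complex with two 2-methoxyethoxy ligands) | CC1=CCO[Al-]1(OCCOC)OCCOC.[Na+] | intermediate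
7 | (Z)-3-iodobut-2-en-1-ol | C/C(I)=C/CO | intermediate
8 | (Z)-3-iodobut-2-enal | C/C(I)=C/C=O | intermediate
9 | (Z)-3-iodo-1,1-dimethoxybut-2-ene | C/C(I)=C/C(OC)OC | intermediate
10 | (3-hydroxypropyl)triphenylphosphonium bromide | OCCC[P+](c1ccccc1)(c1ccccc1)c1ccccc1.[Br-] | starting material
11 | triphenyl[3-(triethylsilyloxy)propyl]phosphonium bromide | CC[Si](CC)(CC)OCCC[P+](c1ccccc1)(c1ccccc1)c1ccccc1.[Br-] | intermediate
12 | hydroxyacetone | CC(=O)CO | starting material
13 | 2,2-dimethoxyacetaldehyde | COC(OC)C=O | starting material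
14 | (3S,4R)-3,4-dihydroxy-5,5-dimethoxypentan-2-one | CC(=O)[C@@H](O)[C@@H](O)C(OC)OC | intermediate
15 | (3S,4R)-4-hydroxy-5,5-dimethoxy-3-(triethylsilyloxy)pentan-2-one | CC(=O)[C@@H](O[Si](CC)(CC)CC)[C@@H](O)C(OC)OC | intermediate
16 | (3S,4R)-5,5-dimethoxy-3-(triethylsilyloxy)-4-(trimethylsilyloxy)pentan-2-one | CC(=O)[C@@H](O[Si](CC)(CC)CC)[C@@H](O[Si](C)(C)C)C(OC)OC | intermediate
17 | triphenyl[3-(triethylsilyloxy)propylidene]phosphorane | CC[Si](CC)(CC)OCCC=P(c1ccccc1)(c1ccccc1)c1ccccc1 | intermediate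
18 | (2R,3R,4Z)-1,1-dimethoxy-4-methyl-3,7-bis(triethylsilyloxy)-2-(trimethylsilyloxy)hept-4-ene | CC[Si](CC)(CC)OCC/C=C(/C)[C@@H](O[Si](CC)(CC)CC)[C@@H](O[Si](C)(C)C)C(OC)OC | intermediate
19 | (2R,3R,4Z)-1,1-dimethoxy-4-methyl-3,7-bis(triethylsilyloxy)hept-4-en-2-ol | CC[Si](CC)(CC)OCC/C=C(/C)[C@@H](O[Si](CC)(CC)CC)[C@@H](O)C(OC)OC | intermediate
20 | (2R,3R)-2,3-dimethyloxirane-2-carboxylic 2,4,6-trichlorobenzoic anhydride | O=C(OC(=O)c1c(Cl)cc(Cl)cc1Cl)[C@]2(C)O[C@@H]2C | intermediate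
21 | (2R,3R,4Z)-1,1-dimethoxy-4-methyl-3,7-bis(triethylsilyloxy)hept-4-en-2-yl (2R,3R)-2,3-dimethyloxirane-2-carboxylate | CC[Si](CC)(CC)OCC/C=C(/C)[C@@H](O[Si](CC)(CC)CC)[C@@H](OC(=O)[C@]1(C)O[C@@H]1C)C(OC)OC | intermediate
22 | dimethyl(alkoxy)sulfonium chloride of the C3 oxygen of 21 (primary silyl group replaced by SMe2+) | C[S+](C)OCC/C=C(/C)[C@@H](O[Si](CC)(CC)CC)[C@@H](OC(=O)[C@]1(C)O[C@@H]1C)C(OC)OC.[Cl-] | intermediate
23 | (2R,3R,4Z)-1,1-dimethoxy-4-methyl-7-oxo-3-(triethylsilyloxy)hept-4-en-2-yl (2R,3R)-2,3-dimethyloxirane-2-carboxylate | O=CC/C=C(/C)[C@@H](O[Si](CC)(CC)CC)[C@@H](OC(=O)[C@]1(C)O[C@@H]1C)C(OC)OC | intermediate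
24 | (2R,3R,4Z,7S,8Z)-7-hydroxy-1,1,10,10-tetramethoxy-4,8-dimethyl-3-(triethylsilyloxy)deca-4,8-dien-2-yl (2R,3R)-2,3-dimethyloxirane-2-carboxylate | COC(OC)/C=C(/C)[C@@H](O)C/C=C(/C)[C@@H](O[Si](CC)(CC)CC)[C@@H](OC(=O)[C@]1(C)O[C@@H]1C)C(OC)OC | intermediate
25 | (2R,3R,4Z,7S,8Z)-7-acetoxy-1,1,10,10-tetramethoxy-4,8-dimethyl-3-(triethylsilyloxy)deca-4,8-dien-2-yl (2R,3R)-2,3-dimethyloxirane-2-carboxylate | COC(OC)/C=C(/C)[C@@H](OC(C)=O)C/C=C(/C)[C@@H](O[Si](CC)(CC)CC)[C@@H](OC(=O)[C@]1(C)O[C@@H]1C)C(OC)OC | intermediate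
26 | bis(2,4,6-trimethylpyridinium) N,O-acetal bis(triflate) of 25 (one OMe at C1 and at C10 replaced by N-collidinium; both new centres undefined) | COC(/C=C(/C)[C@@H](OC(C)=O)C/C=C(/C)[C@@H](O[Si](CC)(CC)CC)[C@@H](OC(=O)[C@]1(C)O[C@@H]1C)C(OC)[n+]1c(C)cc(C)cc1C)[n+]1c(C)cc(C)cc1C.[O-]S(=O)(=O)C(F)(F)F.[O-]S(=O)(=O)C(F)(F)F | intermediate
27 | (2R,3R,4Z,7S,8Z)-7-acetoxy-4,8-dimethyl-1,10-dioxo-3-(triethylsilyloxy)deca-4,8-dien-2-yl (2R,3R)-2,3-dimethyloxirane-2-carboxylate | O=C/C=C(/C)[C@@H](OC(C)=O)C/C=C(/C)[C@@H](O[Si](CC)(CC)CC)[C@@H](OC(=O)[C@]1(C)O[C@@H]1C)C=O | intermediate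
28 | methyl acrylate | C=CC(=O)OC | starting material
29 | methyl (4S,5R,6Z,9S,10Z)-9-acetoxy-4-{[(2R,3R)-2,3-dimethyloxirane-2-carbonyl]oxy}-3-hydroxy-6,10-dimethyl-2-methylidene-12-oxo-5-(triethylsilyloxy)dodeca-6,10-dienoate (C3 epimers) | O=C/C=C(/C)[C@@H](OC(C)=O)C/C=C(/C)[C@@H](O[Si](CC)(CC)CC)[C@@H](OC(=O)[C@]1(C)O[C@@H]1C)C(O)C(=C)C(=O)OC | intermediate
30 | 3-O-methanesulfonate of 29 (C3 epimers) | O=C/C=C(/C)[C@@H](OC(C)=O)C/C=C(/C)[C@@H](O[Si](CC)(CC)CC)[C@@H](OC(=O)[C@]1(C)O[C@@H]1C)C(OS(C)(=O)=O)C(=C)C(=O)OC | intermediate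
31 | methyl (2Z,4S,5R,6Z,9S,10Z)-9-acetoxy-2-(bromomethyl)-4-{[(2R,3R)-2,3-dimethyloxirane-2-carbonyl]oxy}-6,10-dimethyl-12-oxo-5-(triethylsilyloxy)dodeca-2,6,10-trienoate | O=C/C=C(/C)[C@@H](OC(C)=O)C/C=C(/C)[C@@H](O[Si](CC)(CC)CC)[C@@H](OC(=O)[C@]1(C)O[C@@H]1C)/C=C(/C(=O)OC)CBr | intermediate
32 | methyl (3S,6R,7R,8S,9R)-3-acetoxy-8-{[(2R,3R)-2,3-dimethyloxirane-2-carbonyl]oxy}-6-hydroxy-9-(triethylsilyloxy)germacra-1(10)Z,4Z,11(13)-trien-12-oate | C=C(C(=O)OC)[C@@H]1[C@H](O)/C=C(/C)[C@@H](OC(C)=O)C/C=C(/C)[C@@H](O[Si](CC)(CC)CC)[C@H]1OC(=O)[C@]2(C)O[C@@H]2C | intermediate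
33 | (3S,6R,7R,8S,9R)-3-acetoxy-8-{[(2R,3R)-2,3-dimethyloxirane-2-carbonyl]oxy}-9-(triethylsilyloxy)germacra-1(10)Z,4Z,11(13)-trien-12,6-olide | C=C1C(=O)O[C@@H]2/C=C(/C)[C@@H](OC(C)=O)C/C=C(/C)[C@@H](O[Si](CC)(CC)CC)[C@@H](OC(=O)[C@]3(C)O[C@@H]3C)[C@H]12 | intermediate
34 | CNP0299903.1, (3S,6R,7R,8S,9R)-3-acetoxy-8-[(2R,3R)-2,3-epoxy-2-methylbutanoyloxy]-9-hydroxygermacra-1(10)Z,4Z,11(13)-trien-12,6-olide | C=C1C(=O)O[C@@H]2/C=C(/C)[C@@H](OC(C)=O)C/C=C(/C)[C@@H](O)[C@@H](OC(=O)[C@]3(C)O[C@@H]3C)[C@H]12 | target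

**Step count**

Total: 18 steps. Longest linear sequence: 11 steps (steps 8–18, from hydroxyacetone 12 to 34; the branch through acid 4, steps 1–3 then 11–18, is equally long).

**Three steps most likely to fail, with fallbacks**

Step 18 (macrocyclisation/lactonisation). The allylindium species carries the C8 carboxylate in a position from which it can be eliminated to a diene, and the sense of induction from C8 rests on a transition-state argument, not precedent. Fallback: set out from 29 and acetylate it (AcCl, pyridine, CH2Cl2, −20 °C) to the allylic acetate F1. SN2' borylation (B2pin2, CuCl, LiCl, KOAc, DMF, rt) then gives the allylboronate F2. F2 is diluted into toluene (1 mM, 60 °C), where the covalent, non-reducing allylboronate adds to the enal through a closed chair transition state (type 1 allylboration) and cannot expel the C8 oxygen. Aqueous work-up releases hydroxy ester 32, which rejoins the route (1 M HCl to 33 and 34).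

Step 9 (regioselective mono-silylation of diol 14). If O8 and O9 are not told apart at the ketone stage, set out from 14 and protect both hydroxyls as the acetonide F3 (2,2-dimethoxypropane, pyridinium p-toluenesulfonate). Wittig reaction of F3 with ylide 17 gives the (Z)-alkene acetonide F4. Methanolysis (pyridinium p-toluenesulfonate, MeOH, 40 °C) removes the acetonide and the primary silyl ether to give the triol F5. Silylation of F5 with Et3SiCl (2.1 equiv, imidazole, −40 °C) takes the primary and the allylic hydroxyl and leaves the acetal-flanked, least nucleophilic O8 free, which is compound 19.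

Step 16 (Morita–Baylis–Hillman reaction on the α-acyloxy aldehyde). The amine may be slow, epimerise C8 or move the acyl group to the new hydroxyl. Fallback: set out from 27 and add, at −20 °C, 1.1 equiv of [1-(methoxycarbonyl)vinyl]diisobutylaluminium, preformed from i-Bu2AlH, N-methylmorpholine N-oxide and methyl propiolate in THF at 0 °C. This is a direct 1,2-addition of a vinylalane without amine or free alkoxide and gives 29 after work-up; it makes no new compound (none F0).

Further compounds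
F1 | step 18 | methyl (4S,5R,6Z,9S,10Z)-3,9-diacetoxy-4-{[(2R,3R)-2,3-dimethyloxirane-2-carbonyl]oxy}-6,10-dimethyl-2-methylidene-12-oxo-5-(triethylsilyloxy)dodeca-6,10-dienoate (C3 epimers) | O=C/C=C(/C)[C@@H](OC(C)=O)C/C=C(/C)[C@@H](O[Si](CC)(CC)CC)[C@@H](OC(=O)[C@]1(C)O[C@@H]1C)C(OC(C)=O)C(=C)C(=O)OC
F2 | step 18 | methyl (2E,4S,5R,6Z,9S,10Z)-9-acetoxy-4-{[(2R,3R)-2,3-dimethyloxirane-2-carbonyl]oxy}-6,10-dimethyl-12-oxo-2-[(4,4,5,5-tetramethyl-1,3,2-dioxaborolan-2-yl)methyl]-5-(triethylsilyloxy)dodeca-2,6,10-trienoate (C4 cis to CH2B) | O=C/C=C(/C)[C@@H](OC(C)=O)C/C=C(/C)[C@@H](O[Si](CC)(CC)CC)[C@@H](OC(=O)[C@]1(C)O[C@@H]1C)/C=C(/C(=O)OC)CB1OC(C)(C)C(C)(C)O1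
F3 | step 9 | 1-[(4S,5R)-5-(dimethoxymethyl)-2,2-dimethyl-1,3-dioxolan-4-yl]ethan-1-one | CC(=O)[C@H]1OC(C)(C)O[C@H]1C(OC)OC
F4 | step 9 | (4R,5R)-4-(dimethoxymethyl)-2,2-dimethyl-5-[(2Z)-5-(triethylsilyloxy)pent-2-en-2-yl]-1,3-dioxolane | CC[Si](CC)(CC)OCC/C=C(/C)[C@H]1OC(C)(C)O[C@H]1C(OC)OC
F5 | step 9 | (2R,3R,4Z)-1,1-dimethoxy-4-methylhept-4-ene-2,3,7-triol | OCC/C=C(/C)[C@@H](O)[C@@H](O)C(OC)OC
F0 | step 16 | none | none
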